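The target is numbered as a labdane (C1–C20). Everything rests on disconnecting C8–C9, the bond shared by the carbocycle C5–C6–C7–C8–C9–C10 (ring B) and the bridging δ-lactone. The key step closes ring B by an intramolecular Nozaki–Hiyama–Kishi addition of a (Z)-alkenyl triflate at C9 to the C8 methyl ketone; it exploits the 1,3-dioxygenated unit O8–C8–C9–C11–O11 as an allylic-alcohol retron, sets the tertiary carbinol C8 and leaves a C9=C11 alkene whose hydroboration later sets C9 and C11 together. The precursor is an open-chain keto triflate whose C5/C10 pair comes from a Michael addition–alkylation on a menthyloxybutenolide.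

Key step: step 9

Remark on the chemistry: atom labels follow labdane numbering (C2 lactone carbonyl, C1 its CH2, C10 and C8 the methyl-bearing ring carbons with C8 carrying the lactone oxygen O8, C9 the ring CH between them, C5 the ring CH bearing C4(CH3)2 and the acid carbon C3, C6 the ring carbinol, C7 the ring CH2, C11–C16 the side chain with carbinols C11 and C13, C17 and C20 the methyls on C8 and C10); it is assumed that the free hydroxy acid does not re-lactonise under the buffered final deprotection.

Step 1
Reactants: 1 5-hydroxy-3-methylfuran-2(5H)-one (racemic); 2 (−)-menthol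
Product: 3 (5R)-5-menthyloxy-3-methylfuran-2(5H)-one
Conditions: CSA (cat.), toluene, reflux, azeotropic removal of water; crystallisation from hexane, mother liquor re-equilibrated with CSA
Reagents that add atoms: none
Why: Acid-catalysed acetalisation of the pseudo-acid should give both C6 epimers, which interconvert through the oxocarbenium ion under the acid, so that the (5R) epimer with the menthyloxy group needed to steer step 3 can be collected by crystallisation while the other is recycled (crystallisation-driven acetal epimerisation).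

Step 2
Reactants: 4 2-(trimethylsilyl)ethanol; 5 2-methylpropanoyl chloride
Product: 6 2-(trimethylsilyl)ethyl 2-methylpropanoate
Conditions: Et3N, DMAP (cat.), CH2Cl2, 0 → 23 °C
Reagents that add atoms: none
Why: Acylation of the alcohol by the acid chloride (esterification by nucleophilic acyl substitution) gives the fluoride-cleavable ester that will mask the C3 acid; no stereocentre is formed.

Step 3
Reactants: 6 2-(trimethylsilyl)ethyl 2-methylpropanoate; 3 (5R)-5-menthyloxy-3-methylfuran-2(5H)-one; 7 methyl bromoacetate
Product: 10 C10-quaternary menthyloxy lactone, via lithium ester enolate 8 (not isolated), via lactone enolate 9 (not isolated)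
Conditions: LiN(iPr)2, THF, −78 °C; 3, −78 °C; then 7, DMPU, −78 → −30 °C
Reagents that add atoms: none
Why: Tandem Michael addition–enolate alkylation: ester enolate 8 should add to C5 of the butenolide anti to the menthyloxy group on C6, and lactone enolate 9 should then be alkylated at C10 anti to the bulky new C5 substituent, which sets C5 and the quaternary C10 with its methyl group cis to the C4 group.

Step 4
Reactants: 10 C10-quaternary menthyloxy lactone; 11 2-(2-bromoethyl)-2-methyl-1,3-dioxolane
Product: 15 open-chain keto aldehyde, via lithium ester enolate 12 (not isolated), via alkyllithium 13 (not isolated), via lactol 14 (not isolated)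
Conditions: LiN(iPr)2 (1.05 equiv), THF, −78 °C; then 13 (from 11, Li, Et2O, −10 °C), −78 °C; AcOH, −78 °C; pH 7 buffer, 23 °C
Reagents that add atoms: none
Why: Addition of an alkyllithium to a lactone stopped at the lactolate stage: the methyl ester is shielded as its enolate 12 (the lactone carbonyl has no α-hydrogen), 13 adds to C9, and after protonation lactol 14 should open and lose menthol to unveil the C9 ketone and the C6 aldehyde, the acetal stereocentre having done its work.

Step 5
Reactants: 15 open-chain keto aldehyde; 16 diisopropyl (4S,5S)-2-allyl-1,3,2-dioxaborolane-4,5-dicarboxylate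
Product: 17 (6R) homoallylic alcohol
Conditions: 16 (1.5 equiv), 4 Å MS, toluene, −78 °C; aq. NaHCO3
Reagents that add atoms: none
Why: Roush asymmetric allylboration through a chair-like six-membered transition state: the (S,S)-tartrate reagent should deliver the allyl group to the Re face of the aldehyde under reagent control and so set C6 as (R), while the hindered C9 ketone and the esters stay untouched.

Step 6
Reactants: 17 (6R) homoallylic alcohol
Product: 18 C6 tert-butyldimethylsilyl ether
Conditions: TBSOTf, 2,6-lutidine, CH2Cl2, −78 °C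
Reagents that add atoms: tert-butyldimethylsilyl trifluoromethanesulfonate, CC(C)(C)[Si](C)(C)OS(=O)(=O)C(F)(F)F
Why: Silylation of the hindered secondary alcohol with the silyl triflate (silyl ether protection) should be fast enough to forestall lactonisation of O6 onto the C2 ester; no stereocentre is affected.

Step 7
Reactants: 18 C6 tert-butyldimethylsilyl ether
Product: 19 (Z)-enol triflate at C9=C11
Conditions: KN(SiMe3)2, THF, −78 °C; PhNTf2, −78 → 0 °C
Reagents that add atoms: N-phenylbis(trifluoromethanesulfonimide), O=S(=O)(N(c1ccccc1)S(=O)(=O)C(F)(F)F)C(F)(F)F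
Why: Kinetic enolisation of the C9 ketone, whose only α-hydrogens are on C11, should give the (Z)-enolate because C12 avoids the quaternary C10, and O-sulfonylation by PhNTf2 fixes this geometry (enol triflate formation).

Step 8
Reactants: 19 (Z)-enol triflate at C9=C11
Product: 20 C8 methyl ketone enol triflate
Conditions: PdCl2 (10 mol%), CuCl, O2 (1 atm), DMF–H2O (7:1), 23 °C
Reagents that add atoms: water, O (dioxygen is the terminal oxidant)
Why: Tsuji–Wacker oxidation of the terminal alkene should give the C8 methyl ketone with Markovnikov regioselectivity, the electron-poor enol triflate being a poor ligand for divalent palladium; no stereocentre is formed.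

Step 9
Reactants: 20 C8 methyl ketone enol triflate
Product: 21 ring B tertiary allylic alcohol
Conditions: CrCl2 (6 equiv), NiCl2 (1 mol%), DMF, 23 → 50 °C
Reagents that add atoms: none
Why: Zerovalent nickel (from NiCl2 and CrCl2) should insert into the C9–O triflate bond and hand the alkenyl group to chromium with retention of the (Z) geometry, and the trivalent alkenylchromium then adds to the C8 ketone bound to the same chromium centre through a four-centre transition state. The closest known reaction type is the intramolecular Nozaki–Hiyama–Kishi alkenylation of a carbonyl group. Ring B (C5–C6–C7–C8–C9–C10) closes in the 6-exo-trig mode at the C8 carbonyl carbon. C8 is the only new stereocentre: the chair-like transition state places the C4 substituent on C5 and the O6 silyl ether equatorial and C20 axial, and the Cr–O8 bridge holds O8 in the plane of the C9=C11 alkene, that is equatorial and cis to the C1 arm, with C17 axial, while the alkene keeps C12 cis to C8. The step needs chemoselective addition to the ketone in the presence of two esters and a ketal and this facial selectivity at C8, which the low basicity of the organochromium reagent and the allylic strain between C12 and an equatorial C17 should secure.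

Step 10
Reactants: 21 ring B tertiary allylic alcohol
Product: 22 bridged δ-lactone with exocyclic C9=C11
Conditions: NaH (1.2 equiv), THF, 0 → 23 °C; aq. NH4Cl
Reagents that add atoms: none
Why: Base-mediated lactonisation (intramolecular transesterification): the O8 alkoxide, cis to the C1 arm as set in step 9, should attack the C2 methyl ester once ring B twists, and release of the less basic methoxide should drive closure of the bridged δ-lactone; no stereocentre changes.

Step 11
Reactants: 22 bridged δ-lactone with exocyclic C9=C11
Product: 24 C11 hydroxy C13 ketone, via ketal alcohol 23 (not isolated)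
Conditions: BH3·THF, THF, 0 → 23 °C; H2O2, pH 7 buffer, 0 °C; then PPTS, acetone–H2O, 50 °C
Reagents that add atoms: hydrogen peroxide, OO (oxygen on C11); water, O (carbonyl oxygen on C13)
Why: Hydroboration–oxidation followed by ketal hydrolysis: borane should add syn across C9=C11 from the face of the lactone bridge, the other face being screened by the C4 group on C5, with boron on the less hindered C11, so that the (Z) geometry is translated into H9 syn to the lactone bridge and the (11S) carbinol, and mild acid then frees the C13 ketone.

Step 12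
Reactants: 24 C11 hydroxy C13 ketone; 25 vinylmagnesium bromide
Product: 26 protected target (O6 silyl ether and C3 silylethyl ester)
Conditions: 25 (4 equiv), THF, −78 °C; aq. NH4Cl
Reagents that add atoms: none
Why: Chelation-controlled Grignard addition (1,3-induction): the magnesium alkoxide at O11 should tie the C13 ketone into a chair-like six-membered chelate with the C9 substituent equatorial, and axial delivery of vinyl should give the (13S) carbinol, the hindered lactone and ester being slower to react at −78 °C.

Step 13
Reactants: 26 protected target (O6 silyl ether and C3 silylethyl ester)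
Product: 27 CNP0297019.2
Conditions: Bu4NF, AcOH (1:1), THF, 23 °C
Reagents that add atoms: none
Why: Fluoride-induced cleavage of the silyl ether and β-elimination of the 2-(trimethylsilyl)ethyl ester, buffered with acetic acid so that no alkoxide can attack the lactone, should release the C6 hydroxyl and the C3 acid; no stereocentre is touched.

Compound list
1 | 5-hydroxy-3-methylfuran-2(5H)-one (racemic pseudo-acid) | CC1=CC(O)OC1=O | starting material
2 | (−)-menthol, (1R,2S,5R)-5-methyl-2-(propan-2-yl)cyclohexan-1-ol | C[C@@H]1CC[C@H]([C@@H](C1)O)C(C)C | starting material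
3 | (5R)-3-methyl-5-[(1R,2S,5R)-menthyloxy]furan-2(5H)-one | C[C@@H]1CC[C@H]([C@@H](C1)O[C@@H]2OC(=O)C(C)=C2)C(C)C | intermediate
4 | 2-(trimethylsilyl)ethanol | C[Si](C)(C)CCO | starting material
5 | 2-methylpropanoyl chloride | CC(C)C(Cl)=O | starting material
6 | 2-(trimethylsilyl)ethyl 2-methylpropanoate | CC(C)C(=O)OCC[Si](C)(C)C | intermediate
7 | methyl bromoacetate | COC(=O)CBr | starting material
8 | lithium enolate of ester 6 | CC(C)=C(O[Li])OCC[Si](C)(C)C | intermediate
9 | lithium enolate of the Michael adduct lactone (C4 group on C5 anti to the menthyloxy group on C6) | C[C@@H]1CC[C@H]([C@@H](C1)O[C@@H]2OC(O[Li])=C(C)[C@H]2C(C)(C)C(=O)OCC[Si](C)(C)C)C(C)C | intermediate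
10 | γ-lactone with C9 as lactone carbonyl, C10 carrying methyl and CH2CO2CH3, C5 carrying C(CH3)2CO2CH2CH2Si(CH3)3 and C6 as menthyl acetal; C4 group anti to menthyloxy, CH2CO2CH3 anti to the C4 group | C[C@@H]1CC[C@H]([C@@H](C1)O[C@@H]2OC(=O)[C@](C)(CC(=O)OC)[C@H]2C(C)(C)C(=O)OCC[Si](C)(C)C)C(C)C | intermediate
11 | 2-(2-bromoethyl)-2-methyl-1,3-dioxolane | CC1(CCBr)OCCO1 | starting material
12 | lithium enolate of the methyl ester of 10 | C[C@@H]1CC[C@H]([C@@H](C1)O[C@@H]2OC(=O)[C@](C)(C=C(O[Li])OC)[C@H]2C(C)(C)C(=O)OCC[Si](C)(C)C)C(C)C | intermediate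
13 | [2-(2-methyl-1,3-dioxolan-2-yl)ethyl]lithium | [Li]CCC1(C)OCCO1 | intermediate
14 | lactol from addition of 13 to C9 of 10 (2-hydroxytetrahydrofuran, both C9 epimers) | C[C@@H]1CC[C@H]([C@@H](C1)O[C@@H]2OC(O)(CCC3(C)OCCO3)[C@](C)(CC(=O)OC)[C@H]2C(C)(C)C(=O)OCC[Si](C)(C)C)C(C)C | intermediate
15 | open-chain keto aldehyde: C6 aldehyde, C5 bearing the C4 ester group, C10 bearing methyl and CH2CO2CH3, C9 ketone carrying C11–C13 with the C13 dioxolane | O=C[C@H](C(C)(C)C(=O)OCC[Si](C)(C)C)[C@@](C)(CC(=O)OC)C(=O)CCC1(C)OCCO1 | intermediate
16 | diisopropyl (4S,5S)-2-(prop-2-en-1-yl)-1,3,2-dioxaborolane-4,5-dicarboxylate | C=CCB1O[C@H](C(=O)OC(C)C)[C@@H](C(=O)OC(C)C)O1 | starting material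
17 | (6R) homoallylic alcohol (C7–C8=C17 allyl group on the C6 carbinol) | C=CC[C@@H](O)[C@H](C(C)(C)C(=O)OCC[Si](C)(C)C)[C@@](C)(CC(=O)OC)C(=O)CCC1(C)OCCO1 | intermediate
18 | tert-butyldimethylsilyl ether of 17 | C=CC[C@@H](O[Si](C)(C)C(C)(C)C)[C@H](C(C)(C)C(=O)OCC[Si](C)(C)C)[C@@](C)(CC(=O)OC)C(=O)CCC1(C)OCCO1 | intermediate
19 | (Z)-enol triflate of the C9 ketone (C9=C11, triflate oxygen cis to C12) | C=CC[C@@H](O[Si](C)(C)C(C)(C)C)[C@H](C(C)(C)C(=O)OCC[Si](C)(C)C)[C@@](C)(CC(=O)OC)/C(OS(=O)(=O)C(F)(F)F)=C/CC1(C)OCCO1 | intermediate
20 | C8 methyl ketone bearing the (Z)-enol triflate | CC(=O)C[C@@H](O[Si](C)(C)C(C)(C)C)[C@H](C(C)(C)C(=O)OCC[Si](C)(C)C)[C@@](C)(CC(=O)OC)/C(OS(=O)(=O)C(F)(F)F)=C/CC1(C)OCCO1 | intermediate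
21 | ring B cyclohexane: C8 tertiary alcohol (O8 cis to the C1 arm on C10, C17 trans to it), exocyclic (Z) C9=C11 with C12 cis to C8 | C[C@]1(O)C[C@@H](O[Si](C)(C)C(C)(C)C)[C@H](C(C)(C)C(=O)OCC[Si](C)(C)C)[C@@](C)(CC(=O)OC)/C1=C/CC2(C)OCCO2 | intermediate
22 | bridged δ-lactone (2-oxabicyclo[3.3.1]nonan-3-one core, O8–C2) with exocyclic C9=C11 | CC1(OCCO1)C/C=C2/[C@]3(C)CC(=O)O[C@@]2(C)C[C@@H](O[Si](C)(C)C(C)(C)C)[C@@H]3C(C)(C)C(=O)OCC[Si](C)(C)C | intermediate
23 | (11S) alcohol with H9 syn to the lactone bridge, C13 still as dioxolane | CC1(OCCO1)C[C@H](O)[C@H]2[C@]3(C)CC(=O)O[C@@]2(C)C[C@@H](O[Si](C)(C)C(C)(C)C)[C@@H]3C(C)(C)C(=O)OCC[Si](C)(C)C | intermediate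
24 | (11S) β-hydroxy ketone (C13 methyl ketone) | CC(=O)C[C@H](O)[C@H]1[C@]2(C)CC(=O)O[C@@]1(C)C[C@@H](O[Si](C)(C)C(C)(C)C)[C@@H]2C(C)(C)C(=O)OCC[Si](C)(C)C | intermediate
25 | vinylmagnesium bromide | C=C[Mg]Br | starting material
26 | target protected as O6 tert-butyldimethylsilyl ether and C3 2-(trimethylsilyl)ethyl ester, (11S,13S) diol | C=C[C@@](C)(O)C[C@H](O)[C@H]1[C@]2(C)CC(=O)O[C@@]1(C)C[C@@H](O[Si](C)(C)C(C)(C)C)[C@@H]2C(C)(C)C(=O)OCC[Si](C)(C)C | intermediate
27 | CNP0297019.2 | C=C[C@@](C)(O)C[C@H](O)[C@H]1[C@]2(C)CC(=O)O[C@@]1(C)C[C@@H](O)[C@@H]2C(C)(C)C(=O)O | target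

Total step count: 13. Longest linear sequence: 12 steps (steps 1 and 3–13; step 2 is a one-step side branch).

Three steps most likely to fail

Step 9: the alkenylchromium may be protonated before it adds to the hindered methyl ketone, or it may add with poor facial selectivity at C8. Fallback: starting from 20, Miyaura borylation of the enol triflate (B2pin2, PdCl2(dppf), KOPh, toluene, 50 °C) would give the alkenyl pinacolboronate F1 with retention of geometry. A rhodium-catalysed intramolecular 1,2-addition of this isolated alkenylboron to the C8 ketone ([Rh(cod)OH]2, dioxane–H2O, 60 °C) would then return to 21.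

Step 3: the hindered lactone enolate may be quenched by proton transfer from methyl bromoacetate instead of being alkylated. Fallback: starting from 3 and 6, the Michael addition alone (LiN(iPr)2, THF, −78 °C; aq. NH4Cl) would give the Michael adduct lactone F2. Re-enolisation with KN(SiMe3)2 and alkylation with allyl iodide, which carries no acidic hydrogen, would give the allyl lactone F3 with the allyl group anti to the C5 substituent. Ozonolysis in CH2Cl2–MeOH with Ac2O/Et3N work-up would turn the allyl group into the CH2CO2CH3 arm and return to 10.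

Step 10: the tertiary alkoxide may fail to close the strained bridged lactone, or methoxide may reopen it. Fallback: starting from 21, LiOH (THF–H2O, 0 °C) would hydrolyse the unhindered methyl ester to the hydroxy acid F4. Shiina lactonisation (2-methyl-6-nitrobenzoic anhydride, DMAP, Et3N, CH2Cl2) would then activate the acid instead of relying on alkoxide exchange and return to 22.

Further compounds
F1 | step 9 | alkenyl pinacolboronate (boron on C9, cis to C12) | CC(=O)C[C@@H](O[Si](C)(C)C(C)(C)C)[C@H](C(C)(C)C(=O)OCC[Si](C)(C)C)[C@@](C)(CC(=O)OC)/C(B1OC(C)(C)C(C)(C)O1)=C/CC2(C)OCCO2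
F2 | step 3 | Michael adduct lactone (C10–H, both C10 epimers) | C[C@@H]1CC[C@H]([C@@H](C1)O[C@@H]2OC(=O)C(C)[C@H]2C(C)(C)C(=O)OCC[Si](C)(C)C)C(C)C
F3 | step 3 | C10 allyl lactone (allyl anti to the C5 substituent) | C[C@@H]1CC[C@H]([C@@H](C1)O[C@@H]2OC(=O)[C@](C)(CC=C)[C@H]2C(C)(C)C(=O)OCC[Si](C)(C)C)C(C)C
F4 | step 10 | hydroxy acid (free C2 acid, O8–H) | C[C@]1(O)C[C@@H](O[Si](C)(C)C(C)(C)C)[C@H](C(C)(C)C(=O)OCC[Si](C)(C)C)[C@@](C)(CC(=O)O)/C1=C/CC2(C)OCCO2
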